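**Assumptions (one line each)**
- 4‑Methylfuran‑2(5H)‑one, 2‑(3‑bromopropyl)‑1,3‑dioxolane, methyl acrylate and 1,3‑butadiene are commercial. The absolute configuration is set by the enantiomer of the chiral ligand in Step 1.
- The natural C6 methyl‑acetal (OMe on the convex face, cis to H‑5 and Me‑18) is the thermodynamic anomer obtained in Step 7.
- In the β‑keto lactone (Step 4) the cis ring fusion is at least the major equilibrium isomer. Any trans isomer is removed after Step 5.

**Retrosynthetic overview**
1. The target comes from exo‑face hydrogenation of a 16‑methylene‑15‑ketone, which places the 16‑Me endo. That enone comes from Mannich methylenation of a bicyclo[3.2.1]octanone.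
2. The bicyclooctanone forms by 5‑exo α‑keto radical closure (C16→C13) onto the ring‑C cyclohexene.
3. Key step: Diels–Alder of butadiene with a spiro α‑acetyl‑α,β‑unsaturated δ‑lactone. It sets C8 (quaternary) and C9, forms ring C and keeps the lactone cis‑fused. The 6,7‑seco skeleton is built directly and ring B is never made.
4. The spiro quaternary C10 comes from a Ti(III) epoxide‑opening Giese addition of a spiro‑epoxide to methyl acrylate. The ring‑A/THF methyl acetal comes from a SmI2 Reformatsky–aldol closure of a β‑methylbutenolide‑derived bromolactone, so the cis‑fused lactone and C4 quaternary centre are set in advance.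
5. Ring order: THF‑lactone, then ring A, then spiro δ‑lactone, then ring C, then ring D.

---

**Step 1**
Reactants: 1 (4‑methylfuran‑2(5H)‑one); 2 ([3‑(1,3‑dioxolan‑2‑yl)propyl]MgBr)
Product: 3 (α‑bromolactone acetal, C4 quaternary centre as drawn)
Conditions: CuBr·SMe2 (10 mol%), chiral Josiphos‑type ligand (12 mol%), MTBE, –78 °C; then BrCCl2CCl2Br, –78 °C
Reagents that add atoms: 1,2‑dibromo‑1,1,2,2‑tetrachloroethane, ClC(Cl)(Br)C(Cl)(Cl)Br (Br)
Why: Proposed new method: a Cu/chiral‑diphosphine 1,4‑addition of RMgBr to the β,β‑disubstituted butenolide creates the C4 quaternary centre under ligand control, and the Mg‑enolate is brominated in situ so that C5 can later act as a Reformatsky nucleophile (C5 epimers are irrelevant). The closest known reaction is Cu/Josiphos asymmetric conjugate addition of Grignards to 3‑methylcyclohex‑2‑enone with enolate trapping.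

**Step 2**
Reactants: 3
Product: 4 (aldehyde)
Conditions: PPTS, acetone/H2O, 50 °C
Reagents that add atoms: water, O (aldehyde oxygen)
Why: Acid‑catalysed dioxolane hydrolysis unmasks the C10 aldehyde; the bromolactone and the quaternary C4 are untouched.

**Step 3**
Reactants: 4
Product: 5 (cis‑fused 7‑hydroxy‑3a‑methylhexahydroisobenzofuran‑1(3H)‑one)
Conditions: SmI2 (2.3 equiv), THF, –78 → 0 °C
Reagents that add atoms: none
Why: Intramolecular SmI2 Reformatsky–aldol (6‑exo) forms the C5–C10 bond and closes ring A; the tether on C4 forces a cis ring fusion, so H‑5 ends up cis to Me‑18. The new C10–OH is a mixture that is oxidised in the next step.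

**Step 4**
Reactants: 5
Product: 6 (β‑keto lactone)
Conditions: Dess–Martin periodinane, NaHCO3, CH2Cl2, 0 °C
Reagents that add atoms: none
Why: Oxidation of the secondary alcohol to the C10 ketone; this removes the C10 stereocentre, and the cis isomer is the assumed thermodynamic ring fusion.

**Step 5**
Reactants: 6
Product: 7 (exocyclic C10=C20 methylene lactone)
Conditions: CH2Br2, Zn, TiCl4, THF/CH2Cl2, 0 → 25 °C
Reagents that add atoms: dibromomethane, BrCBr (C20 as CH2)
Why: Takai–Lombardo methylenation is neutral to mildly Lewis‑acidic and chemoselective for the ketone over the lactone, so it tolerates the enolisable β‑dicarbonyl.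

**Step 6**
Reactants: 7
Product: 8 (lactol)
Conditions: DIBAL‑H (1.2 equiv), CH2Cl2, –78 °C; Rochelle salt work‑up
Reagents that add atoms: none
Why: Partial reduction of the γ‑lactone to the lactol; the 1,1‑disubstituted alkene is inert, and this is done before the ring‑C/D carbonyls exist so that it is chemoselective.

**Step 7**
Reactants: 8
Product: 9 (ring‑A/THF methyl acetal)
Conditions: MeOH, PPTS (cat.), rt
Reagents that add atoms: methanol, CO (OMe)
Why: Acid‑catalysed acetalisation gives the cyclic methyl acetal; under thermodynamic control the convex (exo) OMe anomer predominates, as in the target.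

**Step 8**
Reactants: 9
Product: 10 (spiro‑epoxide at C10, diastereomeric mixture)
Conditions: DMDO, acetone, –20 → 0 °C
Reagents that add atoms: dimethyldioxirane, CC1(C)OO1 (O)
Why: Neutral epoxidation of the exocyclic alkene leaves the acid‑labile acetal intact; the C10 epoxide stereochemistry is irrelevant because the next step destroys it.

**Step 9**
Reactants: 10; 11 (methyl acrylate)
Product: 12 (hydroxy ester with the C10 quaternary centre)
Conditions: Cp2TiCl2 (2.5 equiv), Zn, methyl acrylate (10 equiv), THF, rt; aqueous work‑up
Reagents that add atoms: none (acrylate is reactant 11)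
Why: Ti(III) radical epoxide opening gives the tertiary C10 radical with C20–OTi, which undergoes Giese addition to the acrylate (Nugent–RajanBabu/Gansäuer chemistry). Axial attack is blocked by the 1,3‑diaxial C19 and the concave THF face, so C9 is delivered from the convex equatorial direction, placing C20 axial and C9 equatorial as required.

**Step 10**
Reactants: 12
Product: 13 (spiro δ‑lactone)
Conditions: PPTS, toluene, 90 °C (Dean–Stark)
Reagents that add atoms: none (MeOH lost)
Why: Acid‑catalysed lactonisation of the 5‑hydroxy ester (Thorpe–Ingold assisted) forms the 7,20‑lactone without touching any stereocentre.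

**Step 11**
Reactants: 13
Product: 14 (α‑acetyl spirolactone)
Conditions: LiHMDS (2.2 equiv), THF, –78 °C; then N‑acetylimidazole, –78 → 0 °C
Reagents that add atoms: N‑acetylimidazole, CC(=O)n1ccnc1 (acetyl, C15/C16)
Why: C‑acylation of the lactone enolate (Claisen type); the second equivalent of base deprotonates the β‑keto lactone and drives the reaction. C8 is left as an epimerisable carbon.

**Step 12**
Reactants: 14
Product: 15 (α‑phenylselenide)
Conditions: PhSeCl, pyridine, CH2Cl2, 0 °C
Reagents that add atoms: benzeneselenenyl chloride, Cl[Se]c1ccccc1 (SePh)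
Why: Electrophilic α‑selenation of the 1,3‑dicarbonyl at C8.

**Step 13**
Reactants: 15
Product: 16 (3‑acetyl‑5,6‑dihydropyran‑2‑one dienophile, spiro at C10)
Conditions: 30% H2O2, CH2Cl2/pyridine, 0 → 25 °C
Reagents that add atoms: none (Se leaves as PhSeOH)
Why: Selenoxide syn‑elimination can only use H‑9, giving the doubly activated C8=C9 alkene with no other regiochemical option.

**Step 14**
Reactants: 16; 17 (1,3‑butadiene)
Product: 18 (Diels–Alder adduct)
Conditions: butadiene (30 equiv), BHT, toluene, sealed tube, 110 °C
Reagents that add atoms: none (butadiene is reactant 17)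
Why: Diels–Alder of butadiene with the alkylidene β‑keto lactone builds ring C and C8/C9 in one step; suprafacial addition to the ring‑locked alkene gives the cis ring fusion (C14 and C11 on one face, C15 cis to H‑9). The diene approaches the face syn to C1 and anti to the branched C5 side, which matches the target configuration.

**Step 15**
Reactants: 18
Product: 19 (bromomethyl ketone)
Conditions: LiHMDS, TMSCl, Et3N, THF, –78 °C; then NBS, –78 °C
Reagents that add atoms: N‑bromosuccinimide, O=C1CCC(=O)N1Br (Br)
Why: C8 is quaternary, so only the acetyl CH3 enolises; the silyl enol ether is brominated by NBS faster than the ring alkene, and basic enolisation avoids ionising the acetal.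

**Step 16**
Reactants: 19
Product: 20 (bicyclo[3.2.1]octan‑15‑one, C16H2)
Conditions: Bu3SnH (syringe pump, 1.5 equiv), AIBN, benzene, 80 °C, 0.005 M
Reagents that add atoms: none (H only)
Why: 5‑exo‑trig radical cyclisation of the α‑keto radical onto C13 of the ring alkene, with C15 axial. Geometry forces C13 and the bridged ring D, and the resulting C12 radical is reduced to CH2.

**Step 17**
Reactants: 20
Product: 21 (Mannich base, C16 epimer mixture)
Conditions: LDA, THF, –78 °C; then CH2=NMe2+ I– (Eschenmoser's salt), –78 → 0 °C
Reagents that add atoms: Eschenmoser's salt, C[N+](C)=C.[I-] (CH2NMe2, C17)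
Why: Regioselective enolisation toward C16 (the only enolisable side) followed by aminomethylation, a Mannich reaction.

**Step 18**
Reactants: 21
Product: 22 (16‑methylene‑15‑ketone)
Conditions: MeI, MeOH, rt; then NaHCO3 or DBU, CH2Cl2
Reagents that add atoms: none (iodomethane only makes the leaving group; NMe3 is lost)
Why: Quaternisation and E1cB (Hofmann‑type) elimination give the exocyclic enone, which fixes C16 as sp2 so its configuration can be set cleanly in the next step.

**Step 19**
Reactants: 22
Product: 23 (ludongnin I)
Conditions: H2 (1 atm), 10% Pd/C, EtOAc, rt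
Reagents that add atoms: none (H only)
Why: Heterogeneous hydrogenation from the less hindered exo face (syn to the C14 bridge) puts H on C16 exo and the new methyl endo, matching the target; the ketone, both lactones and the acetal are untouched.

---

**Compound list**

| No. | Name | SMILES | Role |
|---|---|---|---|
| 1 | 4‑Methylfuran‑2(5H)‑one | CC1=CC(=O)OC1 | starting material |
| 2 | [3‑(1,3‑Dioxolan‑2‑yl)propyl]magnesium bromide | Br[Mg]CCCC1OCCO1 | starting material |
| 3 | 3‑Bromo‑4‑methyl‑4‑[3‑(1,3‑dioxolan‑2‑yl)propyl]oxolan‑2‑one | O=C1OC[C@](C)(CCCC2OCCO2)C1Br | intermediate |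
| 4 | 3‑Bromo‑4‑methyl‑4‑(4‑oxobutyl)oxolan‑2‑one | O=C1OC[C@](C)(CCCC=O)C1Br | intermediate |
| 5 | cis‑7‑Hydroxy‑3a‑methylhexahydroisobenzofuran‑1(3H)‑one | O=C1OC[C@]2(C)CCCC(O)[C@H]12 | intermediate |
| 6 | 3a‑Methylhexahydroisobenzofuran‑1,7‑dione | O=C1OC[C@]2(C)CCCC(=O)[C@H]12 | intermediate |
| 7 | 3a‑Methyl‑7‑methylenehexahydroisobenzofuran‑1(3H)‑one | O=C1OC[C@]2(C)CCCC(=C)[C@H]12 | intermediate |
| 8 | Lactol of 7 (1‑hydroxy‑octahydroisobenzofuran) | OC1OC[C@]2(C)CCCC(=C)[C@H]12 | intermediate |
| 9 | 1‑Methoxy‑3a‑methyl‑7‑methylene‑octahydroisobenzofuran | CO[C@H]1OC[C@]2(C)CCCC(=C)[C@H]12 | intermediate |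
| 10 | Spiro‑epoxide of 9 (C10, diastereomeric mixture) | CO[C@H]1OC[C@]2(C)CCCC3(CO3)[C@H]12 | intermediate |
| 11 | Methyl acrylate | C=CC(=O)OC | starting material |
| 12 | Methyl 3‑[hydroxymethyl‑methoxy‑methyl‑octahydroisobenzofuranyl]propanoate (C10 quaternary) | CO[C@H]1OC[C@]2(C)CCC[C@@](CO)(CCC(=O)OC)[C@H]12 | intermediate |
| 13 | Spiro δ‑lactone (7,20‑lactone) | CO[C@H]1OC[C@]2(C)CCC[C@]3(COC(=O)CC3)[C@H]12 | intermediate |
| 14 | α‑Acetyl spiro δ‑lactone (C8 epimer mixture) | CO[C@H]1OC[C@]2(C)CCC[C@]3(COC(=O)C(C(C)=O)C3)[C@H]12 | intermediate |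
| 15 | α‑Acetyl‑α‑phenylselenyl spiro δ‑lactone | CO[C@H]1OC[C@]2(C)CCC[C@]3(COC(=O)C([Se]c4ccccc4)(C(C)=O)C3)[C@H]12 | intermediate |
| 16 | 3‑Acetyl‑5,6‑dihydropyran‑2‑one dienophile, spiro at C10 | CO[C@H]1OC[C@]2(C)CCC[C@]3(COC(=O)C(C(C)=O)=C3)[C@H]12 | intermediate |
| 17 | 1,3‑Butadiene | C=CC=C | starting material |
| 18 | Diels–Alder adduct (cyclohexene ring C) | CO[C@H]1OC[C@]2(C)CCC[C@]3(COC(=O)[C@@]4(C(C)=O)CC=CC[C@H]43)[C@H]12 | intermediate |
| 19 | Bromomethyl ketone of 18 | CO[C@H]1OC[C@]2(C)CCC[C@]3(COC(=O)[C@@]4(C(=O)CBr)CC=CC[C@H]43)[C@H]12 | intermediate |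
| 20 | Tetracyclic bicyclo[3.2.1]octan‑15‑one (C16H2) | CO[C@H]1OC[C@]2(C)CCC[C@]3(COC(=O)[C@@]45C[C@@H](CC[C@H]43)CC5=O)[C@H]12 | intermediate |
| 21 | Mannich base of 20 (C16 epimers) | CO[C@H]1OC[C@]2(C)CCC[C@]3(COC(=O)[C@@]45C[C@@H](CC[C@H]43)C(CN(C)C)C5=O)[C@H]12 | intermediate |
| 22 | 16‑Methylene‑15‑ketone (exocyclic enone) | CO[C@H]1OC[C@]2(C)CCC[C@]3(COC(=O)[C@@]45C[C@@H](CC[C@H]43)C(=C)C5=O)[C@H]12 | intermediate |
| 23 | Ludongnin I | CO[C@H]1OC[C@]2(C)CCC[C@]3(COC(=O)[C@@]45C[C@@H](CC[C@H]43)[C@@H](C)C5=O)[C@H]12 | target |

**Total step count:** 19. **Longest linear sequence:** 19 (from 1). The other building blocks enter at Steps 1 (2), 9 (11) and 14 (17).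

**Three steps most likely to fail**
1. **Step 1 (asymmetric conjugate addition to the β‑methylbutenolide, then bromination).** The butenolide is a poor, hindered acceptor, and both the enantioselectivity and the enolate bromination are unproven.
 Fallback: build the quaternary centre chemoenzymatically. Desymmetrise the prochiral diester dimethyl 3‑methyl‑3‑[3‑(1,3‑dioxolan‑2‑yl)propyl]glutarate with an esterase (panel hit for the required C4 configuration), reduce the resulting acid to the lactone with BH3·SMe2, and brominate the lactone (LDA, BrCCl2CCl2Br) to reach 3.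
2. **Step 9 (Ti(III) Giese).** The tertiary radical may be trapped by Ti(III) and undergo β‑H elimination, or attack from the wrong face, and the spiro centre might not be formed cleanly.
 Fallback: use a masked α‑benzyloxy ketone in place of the aldehyde acetal in 2. The SmI2 step then delivers the C10 tertiary alcohol carrying C20–OBn. Convert it to the cesium oxalate, do a photoredox (Ir) deoxygenative Giese with methyl acrylate, then hydrogenolyse the benzyl ether to reach 12.
3. **Step 14 (Diels–Alder).** Facial selectivity at the spiro‑adjacent C9 is uncertain, and hetero‑Diels–Alder of the oxadiene competes with the carbo‑Diels–Alder.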